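In ring B the two oxygen-bearing carbons C6 and C9 lie para to each other and the methyl groups sit on C8 and C10, the carbons flanking C9; that is 2,6-dimethyl-1,4-benzoquinone in disguise. Cutting C1–C10 and C4–C5 therefore splits the decalin into this quinone and 4-methylpenta-1,3-diene. One catalytic enantioselective Diels–Alder reaction across the quinone C5=C10 bond closes ring A, makes both bonds and fixes quaternary C10; its precursors are the two achiral commercial compounds themselves. All other centres are then relayed from C10: C5 and C8 by equilibration, C9 by α-face epoxidation of a C9 methylene, C13 by reagent-controlled epoxidation with inversion, C7 by ketol equilibration.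

Key step: step 1

Convention: locants are labdane locants (C1–C10 decalin, C11–C16 side chain, α = face opposite the C10 methyl); from compound 5 onwards every decalin has 5α-H, 8α-CH3 (8β-H) and 10β-CH3 unless stated.

Assumption: in the saturated 6,9-dione the trans-fused 8α-methyl isomer is taken to be the thermodynamic C5/C8 epimer (cis-fused material, if present, is separated and re-equilibrated), and the catalyst enantiomer in step 1 and the ligand enantiomer in step 7 are those that the established stereochemical models assign to the configurations drawn.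

Step 1
Reactants: 1 2,6-dimethyl-1,4-benzoquinone; 2 4-methylpenta-1,3-diene
Product: 3 (4aR,8aS)-2,5,5,8a-tetramethyl-4a,5,8,8a-tetrahydronaphthalene-1,4-dione (cis-fused 4,4,8,10-tetramethyldecalin-2,7-diene-6,9-dione; 5β-H, 10β-CH3)
Conditions: (R)-1-(2-methylphenyl)-3,3-diphenyltetrahydro-1H,3H-pyrrolo[1,2-c][1,3,2]oxazaborole (20 mol %), HNTf2 (20 mol %), 2 (5 equiv, freed of 2-methylpenta-1,3-diene), CH2Cl2, −78 → −20 °C, 48 h
Reagents that add atoms: none
Why: The cationic oxazaborolidine binds the C6 carbonyl oxygen of 1, the carbonyl flanked by two C–H carbons, and so makes C10 (β to that carbonyl) the most electrophilic carbon, which the unsubstituted and most nucleophilic terminus of 2 attacks first while the dimethylated terminus closes on C5 in a concerted but asynchronous [4+2] cycloaddition. The closest known reaction type is the oxazaborolidinium-catalysed enantioselective Diels–Alder reaction of alkyl-substituted 1,4-benzoquinones with acyclic dienes. Ring A is closed as a six-membered carbocycle by suprafacial [4+2] addition that forms C1–C10 and C4–C5 together and therefore gives the cis ring fusion. Quaternary C10 is set by the catalyst, which distinguishes the two C=C bonds of the quinone and shields one face of the bound one, whereas C5 merely follows as cis and is corrected in step 2. The selectivities needed are regiochemical (C1 to C10, not to C5), secured by coordination at the unhindered carbonyl and by the polarised diene, and enantiofacial, secured by the catalyst; endo or exo approach creates no stereocentre. Because the cis methyl of 2 disfavours the s-cis conformer, excess diene and a long reaction time are planned.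

Step 2
Reactants: 3 cis-fused Diels–Alder adduct
Product: 5 trans-fused 4,4,8α,10β-tetramethyl-5α-decalin-6,9-dione, via cis-fused saturated dione 4 (not isolated)
Conditions: H2 (1 atm), 10% Pd/C, MeOH, rt; N2 purge; then NaOMe (0.3 equiv), MeOH, 50 °C
Reagents that add atoms: none
Why: Heterogeneous hydrogenation saturates the C2=C3 alkene and, from the convex β-face of the cis-fused adduct, the C7=C8 enedione bond, and methoxide-mediated enolisation (thermodynamic epimerisation) then inverts C5 to the trans ring fusion and leaves the C8 methyl equatorial (8α), anti to the axial C10 methyl.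

Step 3
Reactants: 5 trans-fused 6,9-dione
Product: 6 6,6-(ethylenedioxy)-4,4,8α,10β-tetramethyl-5α-decalin-9-one
Conditions: (TMSOCH2)2 (1.5 equiv), TMSOTf (5 mol %), CH2Cl2, −78 → −20 °C; pyridine quench
Reagents that add atoms: 1,2-bis(trimethylsilyloxy)ethane, C[Si](C)(C)OCCO[Si](C)(C)C
Why: Noyori-type ketalisation is kinetically selective for the C6 carbonyl because C9 is flanked by quaternary C10 and tertiary C8 (the same discrimination as in the C4-selective ketalisation of 2,2,6-trimethylcyclohexane-1,4-dione), and the aprotic low-temperature conditions do not epimerise C5 or C8.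

Step 4
Reactants: 6 C6-ketal C9-ketone
Product: 7 6,6-(ethylenedioxy)-9-methylidene-4,4,8α,10β-tetramethyl-5α-decalin (C9=C11)
Conditions: Ph3PCH3Br (3 equiv), KOt-Bu (3 equiv), toluene, 90 °C
Reagents that add atoms: methyltriphenylphosphonium bromide, C[P+](c1ccccc1)(c1ccccc1)c1ccccc1.[Br-]
Why: Wittig methylenation with the small unstabilised ylide at elevated temperature is the established olefination of 2,2,6-trisubstituted cyclohexanones, the ketal is inert to base, and any enolisation towards C8 can only return the favoured equatorial 8α-methyl.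

Step 5
Reactants: 7 C9-methylidene ketal
Product: 8 9α,11-epoxide of 7 (spiro-oxirane, oxygen α, C11 β)
Conditions: mCPBA (1.3 equiv), NaHCO3, CH2Cl2, 0 °C
Reagents that add atoms: mCPBA, OOC(=O)c1cccc(Cl)c1
Why: Prilezhaev epoxidation delivers oxygen to the exocyclic C9=C11 bond from the α-face, because the β-face is screened by the axial C10 methyl on the neighbouring carbon, which sets C9 with oxygen α and C11 β as in the target (a carbon nucleophile adding to the C9 ketone would come from the same α-face and give the wrong epimer, hence this detour), while bicarbonate protects the ketal.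

Step 6
Reactants: 8 9α,11-epoxide; 9 3-methylbut-3-en-1-ol
Product: 11 6,6-(ethylenedioxy)labd-13(16)-ene-9α,15-diol, via isoprenol dilithium dianion 10 (not isolated)
Conditions: 9 (3 equiv), n-BuLi (6 equiv), TMEDA (6 equiv), Et2O–hexane, 0 °C → rt; then 8, THF, −78 °C → rt; aq NH4Cl
Reagents that add atoms: none
Why: The allylic dianion of 3-methylbut-3-en-1-ol is a known carbon nucleophile towards epoxides and opens the 2,2-disubstituted oxirane by SN2 attack at its methylene carbon C11, so C9 is untouched and the whole C12–C16 unit arrives with the C13=C16 alkene and the C15 hydroxyl in place.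

Step 7
Reactants: 11 homoallylic alcohol with 9α-hydroxyl
Product: 12 (13S)-13,16-epoxy-6,6-(ethylenedioxy)labdane-9α,15-diol
Conditions: Zr(Ot-Bu)4 (10 mol %), (R,R)-N,N'-dihydroxy-N,N'-bis(2,2-diphenylacetyl)cyclohexane-1,2-diamine (11 mol %), cumene hydroperoxide (1.5 equiv), DMPU, 4 Å MS, toluene, 0 °C
Reagents that add atoms: cumene hydroperoxide, CC(C)(OO)c1ccccc1
Why: Hydroxyl-directed asymmetric epoxidation of a 1,1-disubstituted homoallylic alcohol by a zirconium tert-butoxide–chiral bishydroxamic acid catalyst is reagent-controlled, the unhindered primary C15 alcohol binding the metal, so the chosen ligand enantiomer sets C13 as the (13S)-epoxide regardless of the remote decalin centres.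

Step 8
Reactants: 12 (13S)-epoxy diol
Product: 14 (13R)-9α,13-epoxy-15,16-dihydroxylabdan-6-one, via spiro ether diol ketal 13 (not isolated)
Conditions: CSA (10 mol %), CH2Cl2, 0 °C → rt; then 1 M HCl–THF (1:2), rt
Reagents that add atoms: water, O
Why: Acid-catalysed intramolecular epoxide opening is 5-exo-tet at the tertiary carbon, the axial C9 hydroxyl attacking C13 with inversion to give the (13R) spiro ether and leaving the former epoxide oxygen on C16, and aqueous acid then hydrolyses the congested C6 dioxolane without affecting the tertiary ether.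

Step 9
Reactants: 14 spiro ether diol ketone
Product: 15 (13R)-9α,13-epoxy-6-oxolabdan-15,16-olide
Conditions: TEMPO (20 mol %), PhI(OAc)2 (2.5 equiv), CH2Cl2, rt
Reagents that add atoms: none
Why: TEMPO-catalysed oxidative lactonisation of the 1,4-diol oxidises the unhindered C15 primary alcohol in preference to the neopentyl C16 alcohol, the aldehyde closes to the lactol with the C16 hydroxyl and is oxidised on to the γ-lactone with C15 as carbonyl, and ketone and tertiary ether are inert.

Step 10
Reactants: 15 spirolactone ketone
Product: 16 (13R)-9α,13-epoxy-6-(trimethylsilyloxy)labd-6-en-15,16-olide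
Conditions: TMSOTf (1.3 equiv), Et3N (2.5 equiv), CH2Cl2, 0 °C
Reagents that add atoms: trimethylsilyl trifluoromethanesulfonate, C[Si](C)(C)OS(=O)(=O)C(F)(F)F
Why: Soft enolisation silylates the ketone and not the less acidic lactone and gives only the C6=C7 silyl enol ether, since enolisation towards C5 would set a tetrasubstituted double bond against the C4 gem-dimethyl group (allylic strain).

Step 11
Reactants: 16 silyl enol ether
Product: 18 (13R)-9α,13-epoxy-7α-hydroxy-6-oxolabdan-15,16-olide, via silyloxy epoxide 17 (not isolated)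
Conditions: DMDO (1.1 equiv), acetone–CH2Cl2, −78 → −40 °C; then 0.5 M HCl, THF, 0 °C
Reagents that add atoms: dimethyldioxirane, CC1(C)OO1
Why: Rubottom oxidation: dimethyldioxirane epoxidises the electron-rich silyl enol ether, expected mainly from the α-face away from the axial C4β and C10 methyls, and acidic hydrolysis of the silyloxy epoxide gives the α-hydroxy ketone (drawn as the axial 7α-alcohol), either C7 epimer being acceptable because step 12 equilibrates this centre.

Step 12
Reactants: 18 7α-hydroxy ketone
Product: 19 (13R)-9α,13-epoxy-7β-hydroxy-6-oxolabdan-15,16-olide (target)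
Conditions: DBU (0.3 equiv), toluene, 40 °C, argon
Reagents that add atoms: none
Why: Base-mediated epimerisation of the α-ketol through its enediol moves the C7 hydroxyl into the equatorial 7β position, trans to the 8α-methyl and free of the 1,3-diaxial contact with the C9 oxygen, while the 6-oxo-7-hydroxy constitution is retained because any sp3 substituent at C6 would clash with the C4 and C10 methyls, and C13 is safe because the lactone α-protons are far less acidic than H7.

Compound list
1 | 2,6-dimethyl-1,4-benzoquinone | CC1=CC(=O)C=C(C)C1=O | starting material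
2 | 4-methylpenta-1,3-diene | C=CC=C(C)C | starting material
3 | (4aR,8aS)-2,5,5,8a-tetramethyl-4a,5,8,8a-tetrahydronaphthalene-1,4-dione (cis-fused adduct; 5β-H, 10β-CH3, C2=C3 and C7=C8) | CC1=CC(=O)[C@@H]2C(C)(C)C=CC[C@]2(C)C1=O | intermediate
4 | (2R,4aR,8aS)-2,5,5,8a-tetramethyloctahydronaphthalene-1,4-dione (cis-fused saturated 6,9-dione; 5β-H, 8α-CH3 expected from convex-face hydrogenation) | C[C@@H]1CC(=O)[C@@H]2C(C)(C)CCC[C@]2(C)C1=O | intermediate
5 | (2R,4aS,8aS)-2,5,5,8a-tetramethyloctahydronaphthalene-1,4-dione (trans-fused 6,9-dione; 5α-H, 8α-CH3, 10β-CH3) | C[C@@H]1CC(=O)[C@H]2C(C)(C)CCC[C@]2(C)C1=O | intermediate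
6 | 6,6-(ethylenedioxy)-4,4,8α,10β-tetramethyl-5α-decalin-9-one (C6 ethylene ketal of 5) | C[C@@H]1CC2(OCCO2)[C@H]3C(C)(C)CCC[C@]3(C)C1=O | intermediate
7 | 6,6-(ethylenedioxy)-9-methylidene-4,4,8α,10β-tetramethyl-5α-decalin (C9=C11) | C[C@@H]1CC2(OCCO2)[C@H]3C(C)(C)CCC[C@]3(C)C1=C | intermediate
8 | 9α,11-epoxide of 7 (spiro-oxirane, oxygen on the α-face, C11 β) | C[C@@H]1CC2(OCCO2)[C@H]3C(C)(C)CCC[C@]3(C)[C@@]14CO4 | intermediate
9 | 3-methylbut-3-en-1-ol (isoprenol) | CC(=C)CCO | starting material
10 | dilithium dianion of 9 (2-(2-lithiooxyethyl)allyllithium) | [Li]CC(=C)CCO[Li] | intermediate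
11 | 6,6-(ethylenedioxy)labd-13(16)-ene-9α,15-diol | C[C@@H]1CC2(OCCO2)[C@H]3C(C)(C)CCC[C@]3(C)[C@@]1(O)CCC(=C)CCO | intermediate
12 | (13S)-13,16-epoxy-6,6-(ethylenedioxy)labdane-9α,15-diol | C[C@@H]1CC2(OCCO2)[C@H]3C(C)(C)CCC[C@]3(C)[C@@]1(O)CC[C@@]4(CO4)CCO | intermediate
13 | (13R)-9α,13-epoxy-6,6-(ethylenedioxy)labdane-15,16-diol | C[C@@H]1CC2(OCCO2)[C@H]3C(C)(C)CCC[C@]3(C)[C@@]14CC[C@](CO)(CCO)O4 | intermediate
14 | (13R)-9α,13-epoxy-15,16-dihydroxylabdan-6-one | C[C@@H]1CC(=O)[C@H]2C(C)(C)CCC[C@]2(C)[C@@]13CC[C@](CO)(CCO)O3 | intermediate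
15 | (13R)-9α,13-epoxy-6-oxolabdan-15,16-olide | C[C@@H]1CC(=O)[C@H]2C(C)(C)CCC[C@]2(C)[C@@]13CC[C@@]4(COC(=O)C4)O3 | intermediate
16 | (13R)-9α,13-epoxy-6-(trimethylsilyloxy)labd-6-en-15,16-olide | C[C@@H]1C=C(O[Si](C)(C)C)[C@H]2C(C)(C)CCC[C@]2(C)[C@@]13CC[C@@]4(COC(=O)C4)O3 | intermediate
17 | (13R)-6α,7α;9α,13-diepoxy-6β-(trimethylsilyloxy)labdan-15,16-olide | C[C@@H]1[C@@H]2O[C@]2(O[Si](C)(C)C)[C@H]3C(C)(C)CCC[C@]3(C)[C@@]14CC[C@@]5(COC(=O)C5)O4 | intermediate
18 | (13R)-9α,13-epoxy-7α-hydroxy-6-oxolabdan-15,16-olide | C[C@@H]1[C@H](O)C(=O)[C@H]2C(C)(C)CCC[C@]2(C)[C@@]13CC[C@@]4(COC(=O)C4)O3 | intermediate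
19 | (13R)-9α,13-epoxy-7β-hydroxy-6-oxolabdan-15,16-olide (CNP0291402.1) | C[C@@H]1[C@@H](O)C(=O)[C@H]2C(C)(C)CCC[C@]2(C)[C@@]12CC[C@@]1(COC(=O)C1)O2 | target

Total step count: 12. Longest linear sequence: 12 steps (the route is fully linear; 9 is commercial).

Steps most likely to fail

Step 1 (key cycloaddition). The s-cis conformer of 2 is poorly populated, so the cycloaddition may stall while the cationic catalyst oligomerises the diene, and a slow catalysed pathway would let the unselective background reaction erode the enantiomeric purity. The fallback sets out from 1 and returns at 3. Commercial mesityl oxide is enolised at its acetyl methyl group (LDA, THF, −78 °C; TIPSOTf) to 4-methyl-2-(triisopropylsilyloxy)penta-1,3-diene F1, which keeps the carbon skeleton and the regiochemical bias of 2 but belongs to the 2-silyloxydiene class that reacts readily with quinones under this catalyst. Cycloaddition with 1 under the step 1 catalyst should give the silyl enol ether adduct F2. CsF and PhNTf2 in DME exchange silicon for triflate to give the enol triflate F3. Pd(OAc)2, PPh3, HCO2H and n-Bu3N in DMF at 60 °C then reduce the triflate to the C2=C3 alkene, which is compound 3.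

Step 2 (ring-fusion equilibration). C5 and C8 epimerise together, so the equilibrium may retain a large share of the cis-fused 8β-methyl dione, whose strain is estimated to be close to that of 5. The fallback sets out from 4 and returns at 7. Compound 4 is isolated after the hydrogenation without contact with base, which keeps the 8α-methyl group installed by convex-face delivery of hydrogen. Low-temperature ketalisation as in step 3 gives the cis-fused C6 ketal F4. Non-basic Petasis methylenation (Cp2TiMe2, toluene, 70 °C) gives the cis-fused methylidene ketal F5, in which C8 can no longer epimerise. PPTS in wet acetone frees the cis-fused methylidene ketone F6. NaOMe in MeOH now epimerises C5 alone, and the trans-fused methylidene ketone F7 should be strongly favoured because the cis-fused chair would force the locked 8α-methyl syn-axial to C1. Ketalisation as in step 3 returns 7.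

Step 6 (epoxide opening). The strongly basic dianion may isomerise the epoxide to the C8=C9 allylic alcohol by β-elimination, or substitution at the neopentyl-type C11 may be too slow. The fallback sets out from 8 and returns at 15; it replaces steps 6–9 and gives up reagent control at C13. Commercial furan-3-ylmethanol is converted (MsCl, LiCl, 2,4,6-collidine, DMF, 0 °C) into 3-(chloromethyl)furan F8 and then (Mg, THF, 0 °C) into (furan-3-ylmethyl)magnesium chloride F9. Copper-catalysed opening of 8 with this far less basic nucleophile (CuBr·SMe2 10 mol %, THF, −30 → 0 °C) should give 15,16-epoxy-6,6-(ethylenedioxy)labda-13(16),14-dien-9α-ol F10. Photo-oxygenation in the presence of a hindered amine (O2, hν, rose bengal, i-Pr2NEt, CH2Cl2, −78 °C) gives 6,6-(ethylenedioxy)-9α,16-dihydroxylabd-13-en-15,16-olide F11, with the carbonyl at the carbon remote from the side chain. NaBH4 in EtOH at 0 °C followed by 1 M HCl reduces the lactol and removes the ketal to give 9α-hydroxy-6-oxolabd-13-en-15,16-olide F12. DBU in CH2Cl2 then adds the 9α-hydroxyl to C13 by 5-exo-trig oxa-Michael closure to give 15 together with (13S)-9α,13-epoxy-6-oxolabdan-15,16-olide F13, which is separated and re-subjected to DBU because the addition is reversible.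

Further compounds
F1 | step 1 | 4-methyl-2-(triisopropylsilyloxy)penta-1,3-diene | C=C(O[Si](C(C)C)(C(C)C)C(C)C)C=C(C)C
F2 | step 1 | (4aR,8aS)-2,5,5,8a-tetramethyl-7-(triisopropylsilyloxy)-4a,5,8,8a-tetrahydronaphthalene-1,4-dione (cis-fused adduct, silyl enol ether at C2=C3) | CC1=CC(=O)[C@@H]2C(C)(C)C=C(O[Si](C(C)C)(C(C)C)C(C)C)C[C@]2(C)C1=O
F3 | step 1 | cis-fused adduct C2 enol triflate (C2=C3) | CC1=CC(=O)[C@@H]2C(C)(C)C=C(OS(=O)(=O)C(F)(F)F)C[C@]2(C)C1=O
F4 | step 2 | cis-fused (5β-H) 6,6-(ethylenedioxy)-4,4,8α,10β-tetramethyldecalin-9-one | C[C@@H]1CC2(OCCO2)[C@@H]3C(C)(C)CCC[C@]3(C)C1=O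
F5 | step 2 | cis-fused (5β-H) 6,6-(ethylenedioxy)-9-methylidene-4,4,8α,10β-tetramethyldecalin | C[C@@H]1CC2(OCCO2)[C@@H]3C(C)(C)CCC[C@]3(C)C1=C
F6 | step 2 | cis-fused (5β-H) 9-methylidene-4,4,8α,10β-tetramethyldecalin-6-one | C[C@@H]1CC(=O)[C@@H]2C(C)(C)CCC[C@]2(C)C1=C
F7 | step 2 | trans-fused (5α-H) 9-methylidene-4,4,8α,10β-tetramethyldecalin-6-one | C[C@@H]1CC(=O)[C@H]2C(C)(C)CCC[C@]2(C)C1=C
F8 | step 6 | 3-(chloromethyl)furan | ClCc1ccoc1
F9 | step 6 | (furan-3-ylmethyl)magnesium chloride | Cl[Mg]Cc1ccoc1
F10 | step 6 | 15,16-epoxy-6,6-(ethylenedioxy)labda-13(16),14-dien-9α-ol | C[C@@H]1CC2(OCCO2)[C@H]3C(C)(C)CCC[C@]3(C)[C@@]1(O)CCc1ccoc1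
F11 | step 6 | 6,6-(ethylenedioxy)-9α,16-dihydroxylabd-13-en-15,16-olide (C16 epimers) | C[C@@H]1CC2(OCCO2)[C@H]3C(C)(C)CCC[C@]3(C)[C@@]1(O)CCC1=CC(=O)OC1O
F12 | step 6 | 9α-hydroxy-6-oxolabd-13-en-15,16-olide | C[C@@H]1CC(=O)[C@H]2C(C)(C)CCC[C@]2(C)[C@@]1(O)CCC1=CC(=O)OC1
F13 | step 6 | (13S)-9α,13-epoxy-6-oxolabdan-15,16-olide | C[C@@H]1CC(=O)[C@H]2C(C)(C)CCC[C@]2(C)[C@@]13CC[C@]4(COC(=O)C4)O3
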